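**Retrosynthetic overview**

1. Elemane locants are used: C10 is the quaternary carbon (C14 methyl, C1=C2 vinyl), C9 carries the angelate, C8 the lactone oxygen, C7 the C11(=C13)–C12 lactone unit, C6 the acetate, C5 the C4(=C3)–C15 enal.
2. Late stage: C15 methyl to enal (SeO2, then Dess–Martin), angeloylation at C9 and acetylation at C6 of a bicyclic diol lactone.
3. The cyclohexane is closed last, by intramolecular indium Barbier allylation (C6–C7) of a 3-(bromomethyl)butenolide onto the C6 aldehyde; the γ-lactone ring is formed before it.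
4. The butenolide comes from a Morita–Baylis–Hillman adduct; C8/C9 come from a proline anti-aldol; the C6 aldehyde is carried as an acetal made by a Nef reaction.
5. C10/C5, the first stereocentres, come from an amine–thiourea dienamine Michael addition of tiglaldehyde to 3-methyl-1-nitrobuta-1,3-diene (both achiral).

Assumption: the (1S,2S) antipode of the amine–thiourea catalyst in step 3 gives the Re,Re sense needed; if the sense proves opposite, its mirror image is used and nothing else changes.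

**Route**

Step 1
Reactants: 1 methacrolein (2-methylprop-2-enal); 2 nitromethane
Product: 3 3-methyl-1-nitrobut-3-en-2-ol (racemic)
Conditions: 2 (5 equiv), KOt-Bu (5 mol%), THF/t-BuOH, −20 → 0 °C; AcOH quench
Reagents that add atoms: none
Why: Henry (nitroaldol) 1,2-addition to the enal is kinetically preferred over conjugate addition at low temperature with catalytic base, and the racemic carbinol centre is destroyed in the next step.

Step 2
Reactants: 3 3-methyl-1-nitrobut-3-en-2-ol
Product: 4 (1E)-3-methyl-1-nitrobuta-1,3-diene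
Conditions: MsCl, Et3N, CH2Cl2, −20 → 0 °C; cold solution used at once
Reagents that add atoms: none
Why: Mesylation and E1cB elimination (nitroaldol dehydration) give the conjugated (E)-nitrodiene, which is used immediately because it polymerises.

Step 3
Reactants: 5 tiglaldehyde ((2E)-2-methylbut-2-enal); 4 (1E)-3-methyl-1-nitrobuta-1,3-diene
Product: 6 (2S,3S)-2-ethenyl-2,4-dimethyl-3-(nitromethyl)pent-4-enal
Conditions: 5 (3 equiv), 1-[(1S,2S)-2-aminocyclohexyl]-3-[3,5-bis(trifluoromethyl)phenyl]thiourea (15 mol%), PhCO2H (15 mol%), H2O (2 equiv), toluene, 0 °C → rt (kept below 30 °C)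
Reagents that add atoms: none
Why: Proposed new method: condensation of the primary amine with 5 through the s-trans iminium ion gives the (1E)-dienamine (N anti to the vinyl group), whose α-carbon sits next to the thiourea-bound nitro group, so bond formation occurs at Cα rather than Cγ and at C2 of the nitrodiene (1,4- rather than 1,6-addition) through a synclinal like (Re,Re) Michael transition state that sets quaternary C10 and C5 together as the first stereocentres; the closest known reaction types are the primary-amine–thiourea Michael addition of α,α-disubstituted aldehydes to nitroalkenes and the α-selective dienamine Michael addition of linear enals to nitroalkenes.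

Step 4
Reactants: 6 (2S,3S)-2-ethenyl-2,4-dimethyl-3-(nitromethyl)pent-4-enal
Product: 8 (2S,3S)-3-(dimethoxymethyl)-2-ethenyl-2,4-dimethylpent-4-enal, via sodium aci-nitronate 7 (not isolated)
Conditions: NaOMe (1.05 equiv), MeOH, 0 °C; then added to H2SO4/MeOH, −45 °C, 10 min; cold aq. NaHCO3
Reagents that add atoms: methanol CO
Why: A Nef reaction run in acidic methanol converts the nitronate directly into the dimethyl acetal while the α-quaternary aldehyde, which acetalises far more slowly at −45 °C, is meant to survive, and no stereocentre is touched because C5 is never enolised.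

Step 5
Reactants: 8 (2S,3S)-3-(dimethoxymethyl)-2-ethenyl-2,4-dimethylpent-4-enal; 9 2-[(tert-butyldimethylsilyl)oxy]acetaldehyde
Product: 10 (2S,3S,4S,5S)-2-[(tert-butyldimethylsilyl)oxy]-5-(dimethoxymethyl)-4-ethenyl-3-hydroxy-4,6-dimethylhept-6-enal
Conditions: (S)-proline (20 mol%), DMF, 4 °C, 9 (2.5 equiv) added over 24 h
Reagents that add atoms: none
Why: In this proline-catalysed direct cross-aldol reaction the non-enolisable acceptor 8 is attacked on its Re face by the (E)-enamine of 9 through the hydrogen-bonded chair (Houk–List) transition state, giving the anti (2S,3S) aldol and so setting C8 and C9 under catalyst control.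

Step 6
Reactants: 10 the aldol aldehyde; 11 methyl acrylate
Product: 12 methyl (4S,5S,6S,7S)-4-[(tert-butyldimethylsilyl)oxy]-7-(dimethoxymethyl)-6-ethenyl-3,5-dihydroxy-6,8-dimethyl-2-methylidenenon-8-enoate (C3 epimers)
Conditions: DABCO (1 equiv), 11 (5 equiv), 1,4-dioxane/H2O 1:1, rt
Reagents that add atoms: none
Why: The Morita–Baylis–Hillman reaction of the α-oxygenated aldehyde installs C11–C13, and the new carbinol centre at C7 forms as a mixture that is irrelevant because C7 becomes sp2 in step 8.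

Step 7
Reactants: 12 the Morita–Baylis–Hillman adduct
Product: 15 (5R)-5-[(2S,3S,4S)-3-ethenyl-5-methoxy-3-methyl-4-(prop-1-en-2-yl)oxolan-2-yl]-4-hydroxy-3-methylideneoxolan-2-one (epimers at C4 and at the acetal carbon), via triol ester 13 (not isolated), via hydroxy lactone 14 (not isolated)
Conditions: CSA (10 mol%), MeOH, rt; evaporate; CSA (5 mol%), CH2Cl2, rt
Reagents that add atoms: none
Why: Acidic methanolysis removes the silyl ether, the freed C8 hydroxyl lactonises onto the methyl ester, and the C9 hydroxyl closes onto the dimethyl acetal to give a five-membered cyclic methyl acetal that masks both the C9 hydroxyl and the C6 aldehyde without touching any existing stereocentre.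

Step 8
Reactants: 15 the hydroxy methylene lactone
Product: 16 (5R)-3-(bromomethyl)-5-[(2S,3S,4S)-3-ethenyl-5-methoxy-3-methyl-4-(prop-1-en-2-yl)oxolan-2-yl]furan-2(5H)-one (anomers)
Conditions: CBr4, PPh3, CH2Cl2, 0 °C
Reagents that add atoms: carbon tetrabromide BrC(Br)(Br)Br
Why: Appel bromination of the Morita–Baylis–Hillman alcohol proceeds with allylic transposition (SN2′) to the conjugated 3-(bromomethyl)butenolide, the thermodynamic allylic bromide, which erases the C7 carbinol centre.

Step 9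
Reactants: 16 the bromomethyl butenolide
Product: 18 (3aR,4S,5S,6S,7S,7aR)-6-ethenyl-4,7-dihydroxy-6-methyl-3-methylidene-5-(prop-1-en-2-yl)hexahydro-1-benzofuran-2(3H)-one, via lactol 17 (not isolated)
Conditions: 1 M aq. HCl/THF 1:3, rt, 2 h; then In powder (2 equiv), rt
Reagents that add atoms: water O
Why: Acetal hydrolysis unmasks the γ-lactol/aldehyde and an intramolecular indium-mediated Barbier allylation through the γ-carbon (C7) closes the cyclohexane, the tether enforcing cis ring fusion at C7/C8 and the chair Zimmerman–Traxler transition state with both ring-forming substituents equatorial placing the new C6 hydroxyl trans to the C7–C11 bond.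

Step 10
Reactants: 18 the diol lactone
Product: 19 (3aR,4S,5S,6S,7S,7aR)-6-ethenyl-7-hydroxy-6-methyl-3-methylidene-2-oxo-5-(prop-1-en-2-yl)octahydro-1-benzofuran-4-yl acetate
Conditions: Ac2O (1.1 equiv), pyridine, CH2Cl2, −20 → 0 °C
Reagents that add atoms: acetic anhydride CC(=O)OC(C)=O
Why: Selective acetylation occurs at the less hindered C6 hydroxyl because the C9 hydroxyl is flanked by the quaternary carbon and reacts much more slowly.

Step 11
Reactants: 19 the C6 monoacetate; 20 angelic acid ((2Z)-2-methylbut-2-enoic acid)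
Product: 21 (3aR,4S,5S,6S,7S,7aR)-4-acetoxy-6-ethenyl-6-methyl-3-methylidene-2-oxo-5-(prop-1-en-2-yl)octahydro-1-benzofuran-7-yl (2Z)-2-methylbut-2-enoate
Conditions: 20 (3 equiv), 2,4,6-Cl3C6H2COCl (3 equiv), Et3N (3 equiv), toluene, rt, 2 h; then 19, 75 °C
Reagents that add atoms: none
Why: Yamaguchi esterification through the mixed anhydride, run without DMAP so that the (Z)-angelate does not isomerise to the tiglate, acylates the hindered C9 hydroxyl with retention.

Step 12
Reactants: 21 the isopropenyl diester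
Product: 23 (3aR,4S,5R,6S,7S,7aR)-4-acetoxy-6-ethenyl-6-methyl-3-methylidene-2-oxo-5-(3-oxoprop-1-en-2-yl)octahydro-1-benzofuran-7-yl (2Z)-2-methylbut-2-enoate (the target, CNP0252310.2), via allylic alcohol 22 (not isolated)
Conditions: SeO2 (0.5 equiv), t-BuOOH (3 equiv), CH2Cl2, rt; crude, then Dess–Martin periodinane, CH2Cl2, 0 °C
Reagents that add atoms: tert-butyl hydroperoxide CC(C)(C)OO; selenium dioxide O=[Se]=O
Why: SeO2 allylic oxidation (ene reaction then [2,3]-sigmatropic shift) is selective for the methyl group of the electron-rich isopropenyl alkene over the electron-poor enoate alkenes and the vinyl group, which has no allylic hydrogen, and Dess–Martin oxidation of the crude allylic alcohol completes the enal without touching a stereocentre.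

**Compound list**

1 | methacrolein (2-methylprop-2-enal) | C=C(C)C=O | starting material
2 | nitromethane | C[N+](=O)[O-] | starting material
3 | 3-methyl-1-nitrobut-3-en-2-ol (racemic) | C=C(C)C(O)C[N+](=O)[O-] | intermediate
4 | (1E)-3-methyl-1-nitrobuta-1,3-diene | C=C(C)/C=C/[N+](=O)[O-] | intermediate
5 | tiglaldehyde, (2E)-2-methylbut-2-enal | C/C=C(\C)C=O | starting material
6 | (2S,3S)-2-ethenyl-2,4-dimethyl-3-(nitromethyl)pent-4-enal | C=C[C@](C)(C=O)[C@@H](C[N+](=O)[O-])C(C)=C | intermediate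
7 | sodium aci-nitronate of 6 (the CH2NO2 carbon becomes CH=N(O)ONa; other centres as in 6) | [Na+].C=C[C@](C)(C=O)[C@@H](C=[N+]([O-])[O-])C(C)=C | intermediate
8 | (2S,3S)-3-(dimethoxymethyl)-2-ethenyl-2,4-dimethylpent-4-enal | C=C[C@](C)(C=O)[C@@H](C(OC)OC)C(C)=C | intermediate
9 | 2-[(tert-butyldimethylsilyl)oxy]acetaldehyde | O=CCO[Si](C)(C)C(C)(C)C | starting material
10 | (2S,3S,4S,5S)-2-[(tert-butyldimethylsilyl)oxy]-5-(dimethoxymethyl)-4-ethenyl-3-hydroxy-4,6-dimethylhept-6-enal | O=C[C@@H](O[Si](C)(C)C(C)(C)C)[C@@H](O)[C@@](C)(C=C)[C@@H](C(OC)OC)C(C)=C | intermediate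
11 | methyl acrylate | C=CC(=O)OC | starting material
12 | methyl (4S,5S,6S,7S)-4-[(tert-butyldimethylsilyl)oxy]-7-(dimethoxymethyl)-6-ethenyl-3,5-dihydroxy-6,8-dimethyl-2-methylidenenon-8-enoate (C3 epimers) | C=C(C(=O)OC)C(O)[C@@H](O[Si](C)(C)C(C)(C)C)[C@@H](O)[C@@](C)(C=C)[C@@H](C(OC)OC)C(C)=C | intermediate
13 | methyl (4S,5S,6S,7S)-7-(dimethoxymethyl)-6-ethenyl-3,4,5-trihydroxy-6,8-dimethyl-2-methylidenenon-8-enoate (C3 epimers) | C=C(C(=O)OC)C(O)[C@@H](O)[C@@H](O)[C@@](C)(C=C)[C@@H](C(OC)OC)C(C)=C | intermediate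
14 | (5S)-5-[(1S,2S,3S)-3-(dimethoxymethyl)-2-ethenyl-1-hydroxy-2,4-dimethylpent-4-en-1-yl]-4-hydroxy-3-methylideneoxolan-2-one (C4 epimers) | C=C1C(=O)O[C@@H]([C@@H](O)[C@@](C)(C=C)[C@@H](C(OC)OC)C(C)=C)C1O | intermediate
15 | (5R)-5-[(2S,3S,4S)-3-ethenyl-5-methoxy-3-methyl-4-(prop-1-en-2-yl)oxolan-2-yl]-4-hydroxy-3-methylideneoxolan-2-one (epimers at C4 and the acetal carbon) | C=C1C(=O)O[C@@H]([C@H]2OC(OC)[C@@H](C(C)=C)[C@]2(C)C=C)C1O | intermediate
16 | (5R)-3-(bromomethyl)-5-[(2S,3S,4S)-3-ethenyl-5-methoxy-3-methyl-4-(prop-1-en-2-yl)oxolan-2-yl]furan-2(5H)-one (anomers) | BrCC1=C[C@H]([C@H]2OC(OC)[C@@H](C(C)=C)[C@]2(C)C=C)OC1=O | intermediate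
17 | (5R)-3-(bromomethyl)-5-[(2S,3S,4S)-3-ethenyl-5-hydroxy-3-methyl-4-(prop-1-en-2-yl)oxolan-2-yl]furan-2(5H)-one (lactol, anomers) | BrCC1=C[C@H]([C@H]2OC(O)[C@@H](C(C)=C)[C@]2(C)C=C)OC1=O | intermediate
18 | (3aR,4S,5S,6S,7S,7aR)-6-ethenyl-4,7-dihydroxy-6-methyl-3-methylidene-5-(prop-1-en-2-yl)hexahydro-1-benzofuran-2(3H)-one | C=C[C@]1(C)[C@H](O)[C@@H]2OC(=O)C(=C)[C@@H]2[C@@H](O)[C@H]1C(C)=C | intermediate
19 | (3aR,4S,5S,6S,7S,7aR)-6-ethenyl-7-hydroxy-6-methyl-3-methylidene-2-oxo-5-(prop-1-en-2-yl)octahydro-1-benzofuran-4-yl acetate | C=C[C@]1(C)[C@H](O)[C@@H]2OC(=O)C(=C)[C@@H]2[C@@H](OC(C)=O)[C@H]1C(C)=C | intermediate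
20 | angelic acid, (2Z)-2-methylbut-2-enoic acid | C/C=C(/C)C(=O)O | starting material
21 | (3aR,4S,5S,6S,7S,7aR)-4-acetoxy-6-ethenyl-6-methyl-3-methylidene-2-oxo-5-(prop-1-en-2-yl)octahydro-1-benzofuran-7-yl (2Z)-2-methylbut-2-enoate | C=C[C@]1(C)[C@H](OC(=O)/C(C)=C\C)[C@@H]2OC(=O)C(=C)[C@@H]2[C@@H](OC(C)=O)[C@H]1C(C)=C | intermediate
22 | (3aR,4S,5S,6S,7S,7aR)-4-acetoxy-6-ethenyl-5-(3-hydroxyprop-1-en-2-yl)-6-methyl-3-methylidene-2-oxooctahydro-1-benzofuran-7-yl (2Z)-2-methylbut-2-enoate | C=C[C@]1(C)[C@H](OC(=O)/C(C)=C\C)[C@@H]2OC(=O)C(=C)[C@@H]2[C@@H](OC(C)=O)[C@H]1C(=C)CO | intermediate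
23 | (3aR,4S,5R,6S,7S,7aR)-4-acetoxy-6-ethenyl-6-methyl-3-methylidene-2-oxo-5-(3-oxoprop-1-en-2-yl)octahydro-1-benzofuran-7-yl (2Z)-2-methylbut-2-enoate | C=C[C@]1(C)[C@H](OC(=O)/C(C)=C\C)[C@@H]2OC(=O)C(=C)[C@@H]2[C@@H](OC(C)=O)[C@H]1C(=C)C=O | target

**Step count**

Total steps: 12. Longest linear sequence: 12 steps (1 to 23).

**Steps most likely to fail, with fallbacks**

Step 3 (the proposed new step). The risks are γ- instead of α-attack of the dienamine, 1,6-addition or cycloaddition with the nitrodiene, and weak control of the dienamine geometry (methyl against vinyl). The fallback sets out from 4 and comes back at 6, using only known reactions: the vinyl group is carried as a saturated selenide so that the established Michael addition of α,α-dialkyl aldehydes applies. Commercial methyl 4-bromo-2-methylbutanoate is treated with PhSeNa (from PhSeSePh and NaBH4, EtOH) to give methyl 2-methyl-4-(phenylselanyl)butanoate F1. Reduction with i-Bu2AlH at −78 °C gives 2-methyl-4-(phenylselanyl)butanal F2. F2 and 4 react under the same primary-amine–thiourea catalyst (E-enamine with the longer chain anti to nitrogen; the diastereomer ratio is expected to be moderate and the isomers are separated) to give (2S,3S)-2,4-dimethyl-3-(nitromethyl)-2-[2-(phenylselanyl)ethyl]pent-4-enal F3. NaIO4 in aqueous THF gives the selenoxide of F3 F4, which undergoes syn-elimination at room temperature to 6.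

Step 4. The free aldehyde may be acetalised as well, or may trap the C6 oxocarbenium ion to give a cyclic 2,5-dimethoxyoxolane. The fallback sets out from 6 and comes back at 8, protecting the aldehyde first. Compound 6 and H2NNMe2 (MgSO4, CH2Cl2) give (E)-2-[(2S,3S)-2-ethenyl-2,4-dimethyl-3-(nitromethyl)pent-4-en-1-ylidene]-1,1-dimethylhydrazine F5. NaOMe in MeOH gives the sodium aci-nitronate of F5 F6, which in H2SO4/MeOH at −45 °C gives (E)-2-[(2S,3S)-3-(dimethoxymethyl)-2-ethenyl-2,4-dimethylpent-4-en-1-ylidene]-1,1-dimethylhydrazine F7. CuCl2 in THF/pH 7 buffer cleaves the hydrazone, leaving the acetal, to give 8.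

Step 5. The silyloxyacetaldehyde may simply dimerise faster than it adds to the hindered acceptor. The fallback sets out from 8 and comes back at 15; C8/C9 are set by organocatalytic epoxidation instead of an aldol reaction. Compound 8 and Ph3P=CHCHO (benzene, 40 °C) give (2E,4R,5S)-5-(dimethoxymethyl)-4-ethenyl-4,6-dimethylhepta-2,6-dienal F8. H2O2 with (R)-2-[bis(3,5-bis(trifluoromethyl)phenyl)(trimethylsilyloxy)methyl]pyrrolidine (10 mol%, CH2Cl2) gives (2R,3S)-3-[(3S,4S)-4-(dimethoxymethyl)-3,5-dimethylhexa-1,5-dien-3-yl]oxirane-2-carbaldehyde F9. DABCO and methyl acrylate give methyl 2-{hydroxy[(2S,3S)-3-[(3S,4S)-4-(dimethoxymethyl)-3,5-dimethylhexa-1,5-dien-3-yl]oxiran-2-yl]methyl}prop-2-enoate F10. With CSA in CH2Cl2 the ester carbonyl opens the epoxide at C8 (five-membered ring closure, inversion), and the C9 hydroxyl set free from the epoxide oxygen closes onto the acetal, giving 15.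

Further compounds
F1 | step 3 | methyl 2-methyl-4-(phenylselanyl)butanoate (racemic) | COC(=O)C(C)CC[Se]c1ccccc1
F2 | step 3 | 2-methyl-4-(phenylselanyl)butanal (racemic) | O=CC(C)CC[Se]c1ccccc1
F3 | step 3 | (2S,3S)-2,4-dimethyl-3-(nitromethyl)-2-[2-(phenylselanyl)ethyl]pent-4-enal | c1ccccc1[Se]CC[C@](C)(C=O)[C@@H](C[N+](=O)[O-])C(C)=C
F4 | step 3 | selenoxide of F3, (2S,3S)-2,4-dimethyl-3-(nitromethyl)-2-[2-(phenylseleninyl)ethyl]pent-4-enal | [O-][Se+](CC[C@](C)(C=O)[C@@H](C[N+](=O)[O-])C(C)=C)c1ccccc1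
F5 | step 4 | (E)-2-[(2S,3S)-2-ethenyl-2,4-dimethyl-3-(nitromethyl)pent-4-en-1-ylidene]-1,1-dimethylhydrazine | C=C[C@](C)(/C=N/N(C)C)[C@@H](C[N+](=O)[O-])C(C)=C
F6 | step 4 | sodium aci-nitronate of F5 | [Na+].C=C[C@](C)(/C=N/N(C)C)[C@@H](C=[N+]([O-])[O-])C(C)=C
F7 | step 4 | (E)-2-[(2S,3S)-3-(dimethoxymethyl)-2-ethenyl-2,4-dimethylpent-4-en-1-ylidene]-1,1-dimethylhydrazine | C=C[C@](C)(/C=N/N(C)C)[C@@H](C(OC)OC)C(C)=C
F8 | step 5 | (2E,4R,5S)-5-(dimethoxymethyl)-4-ethenyl-4,6-dimethylhepta-2,6-dienal | O=C/C=C/[C@@](C)(C=C)[C@@H](C(OC)OC)C(C)=C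
F9 | step 5 | (2R,3S)-3-[(3S,4S)-4-(dimethoxymethyl)-3,5-dimethylhexa-1,5-dien-3-yl]oxirane-2-carbaldehyde | O=C[C@@H]1O[C@H]1[C@@](C)(C=C)[C@@H](C(OC)OC)C(C)=C
F10 | step 5 | methyl 2-{hydroxy[(2S,3S)-3-[(3S,4S)-4-(dimethoxymethyl)-3,5-dimethylhexa-1,5-dien-3-yl]oxiran-2-yl]methyl}prop-2-enoate (carbinol epimers) | C=C(C(=O)OC)C(O)[C@@H]1O[C@H]1[C@@](C)(C=C)[C@@H](C(OC)OC)C(C)=C
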